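**Retrosynthetic overview**

1. The C1=C10 oxirane is put in last by epoxidation of the only electron-rich alkene. Before that, the C3 benzoate and the C8 (2R,3R)-epoxyangelate are attached to a ten-membered 3-oxo-8-hydroxy core, with C3 set by oxazaborolidine reduction and C8 by Mitsunobu inversion.
2. The ten-membered ring is closed at C3–C4 by an intramolecular Nozaki–Hiyama–Kishi reaction of a Z-alkenyl iodide with an aldehyde.
3. The open chain comes from a Barbier allylation (C7–C8) that joins an eight-carbon bromomethyl butenolide (C4–C7, C11–C13, C15) to a seven-carbon β,γ-unsaturated aldehyde (C1–C3, C8–C10, C14). This step also sets C7 and C8 and unveils the α-methylene lactone.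
4. The butenolide is made from acrolein, propynyl Grignard reagent and 2-(bromomethyl)acrylic acid; the aldehyde from but-3-yn-1-ol, AlMe3 and oxirane; the side-chain acid from methyl angelate; benzoic acid from benzaldehyde.
5. Ring order: butenolide (metathesis), which becomes the α-methylene lactone at the coupling, then the ten-membered carbocycle, then the 1,10-oxirane (the side-chain oxirane is made separately).

Assumption: germacrane numbering is used (lactone oxygen on C6, acyloxy on C8, benzoate on C3, oxirane at C1/C10, C14 on C10, C15 on C4), and the seven starting materials are taken as commercial.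

**Butenolide fragment**

Step 1
Reactants: 1 acrolein; 2 prop-1-yn-1-ylmagnesium bromide
Product: 3 rac-hex-1-en-4-yn-3-ol
Conditions: THF, −78 to 0 °C; sat. aq. NH4Cl
Reagents that add atoms: none
Why: 1,2-addition of the alkynyl Grignard reagent to the enal carbonyl gives the racemic carbinol that carries C4–C7 and C15.

Step 2
Reactants: 3 rac-hex-1-en-4-yn-3-ol
Product: 5 rac-(4Z)-5-iodohexa-1,4-dien-3-ol, via cyclic sodium alkenylalanate 4 (not isolated)
Conditions: NaAlH2(OCH2CH2OMe)2, THF, 0 °C to rt; EtOAc; then I2, THF, −78 °C; aq. Na2S2O3, aq. potassium sodium tartrate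
Reagents that add atoms: iodine I2, [I][I]
Why: alkoxide-directed trans-hydroalumination puts aluminium on C4 cis to the carbinol carbon, and iodinolysis with retention gives the Z alkenyl iodide (hydroalumination–iodination), the vinyl group being untouched.

Step 3
Reactants: 5 rac-(4Z)-5-iodohexa-1,4-dien-3-ol
Product: 6 (3S,4Z)-5-iodohexa-1,4-dien-3-ol
Conditions: immobilised Candida antarctica lipase B, vinyl acetate, hexane, 30 °C, to about 55% conversion; chromatography
Reagents that add atoms: none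
Why: enzymatic kinetic resolution (Kazlauskas rule, large iodoalkenyl against medium vinyl) acetylates the R alcohol and leaves the S alcohol, which sets C6 (at most about 45% yield).

Step 4
Reactants: 6 (3S,4Z)-5-iodohexa-1,4-dien-3-ol; 7 2-(bromomethyl)prop-2-enoic acid
Product: 8 (3S,4Z)-5-iodohexa-1,4-dien-3-yl 2-(bromomethyl)prop-2-enoate
Conditions: DCC, DMAP (5 mol %), CH2Cl2, 0 °C
Reagents that add atoms: none
Why: Steglich esterification under cold, nearly neutral conditions acylates the doubly allylic alcohol without ionisation, so C6 is retained.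

Step 5
Reactants: 8 (3S,4Z)-5-iodohexa-1,4-dien-3-yl 2-(bromomethyl)prop-2-enoate
Product: 9 (5S)-3-(bromomethyl)-5-[(1Z)-2-iodoprop-1-en-1-yl]furan-2(5H)-one
Conditions: second-generation Grubbs catalyst RuCl2(=CHPh)(H2IMes)(PCy3) (5 mol %), toluene (5 mM), 80 °C
Reagents that add atoms: none
Why: ring-closing metathesis between the terminal vinyl group and the acrylate alkene closes the butenolide (C7=C11) with loss of ethene, the trisubstituted iodoalkene and the allylic bromide being inert to the ruthenium carbene.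

**Aldehyde fragment**

Step 6
Reactants: 10 but-3-yn-1-ol
Product: 11 1-[(but-3-yn-1-yloxy)methyl]-4-methoxybenzene
Conditions: NaH, 4-methoxybenzyl chloride, Bu4NI (cat.), THF, 0 °C to rt
Reagents that add atoms: 4-methoxybenzyl chloride, COc1ccc(CCl)cc1
Why: Williamson etherification protects the oxygen on the carbon that later becomes the C8 aldehyde.

Step 7
Reactants: 11 1-[(but-3-yn-1-yloxy)methyl]-4-methoxybenzene; 12 oxirane
Product: 15 (3E)-6-[(4-methoxybenzyl)oxy]-4-methylhex-3-en-1-ol, via alkenyldimethylalane 13 (not isolated), via lithium alkenylalanate 14 (not isolated)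
Conditions: AlMe3 (2.5 equiv), Cp2ZrCl2 (0.2 equiv), CH2Cl2, 0 °C to rt; evaporate; n-BuLi, hexane/THF, −78 °C; oxirane, −78 to 0 °C; aq. potassium sodium tartrate
Reagents that add atoms: trimethylaluminium, C[Al](C)C
Why: Negishi zirconium-catalysed syn-carboalumination puts methyl (C14) on the internal and aluminium on the terminal alkyne carbon, and the alanate opens oxirane with retention, which fixes the E geometry of C1=C10.

Step 8
Reactants: 15 (3E)-6-[(4-methoxybenzyl)oxy]-4-methylhex-3-en-1-ol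
Product: 16 tert-butyl{[(3E)-6-[(4-methoxybenzyl)oxy]-4-methylhex-3-en-1-yl]oxy}dimethylsilane
Conditions: TBSCl, imidazole, DMF, rt
Reagents that add atoms: tert-butyldimethylsilyl chloride, CC(C)(C)[Si](C)(C)Cl
Why: silylation masks the C3 oxygen so that the two chain ends stay differentiated.

Step 9
Reactants: 16 tert-butyl{[(3E)-6-[(4-methoxybenzyl)oxy]-4-methylhex-3-en-1-yl]oxy}dimethylsilane
Product: 17 (3E)-6-{[tert-butyl(dimethyl)silyl]oxy}-3-methylhex-3-en-1-ol
Conditions: DDQ, CH2Cl2/pH 7 phosphate buffer, 0 °C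
Reagents that add atoms: none
Why: oxidative cleavage of the electron-rich benzyl ether (hydride abstraction, then hydrolysis) frees the C8 alcohol while the silyl ether and the alkene survive.

Step 10
Reactants: 17 (3E)-6-{[tert-butyl(dimethyl)silyl]oxy}-3-methylhex-3-en-1-ol
Product: 18 (3E)-6-{[tert-butyl(dimethyl)silyl]oxy}-3-methylhex-3-enal
Conditions: Dess–Martin periodinane, NaHCO3, CH2Cl2, 0 °C; used crude
Reagents that add atoms: none
Why: buffered Dess–Martin oxidation gives the β,γ-unsaturated aldehyde without moving the alkene into conjugation.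

**Side-chain acid and benzoic acid**

Step 11
Reactants: 19 methyl (2Z)-2-methylbut-2-enoate (methyl angelate)
Product: 20 (2Z)-2-methylbut-2-en-1-ol
Conditions: iBu2AlH (2.2 equiv), CH2Cl2, −78 °C; aq. potassium sodium tartrate
Reagents that add atoms: none
Why: 1,2-reduction of the ester with the aluminium hydride keeps the Z alkene.

Step 12
Reactants: 20 (2Z)-2-methylbut-2-en-1-ol
Product: 21 [(2S,3R)-2,3-dimethyloxiran-2-yl]methanol
Conditions: Ti(OiPr)4, L-(+)-diethyl tartrate, tert-butyl hydroperoxide, 4 Å molecular sieves, CH2Cl2, −20 °C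
Reagents that add atoms: tert-butyl hydroperoxide, CC(C)(C)OO
Why: Sharpless asymmetric epoxidation with L-(+)-tartrate delivers oxygen to the same alkene face as in the geraniol case, giving the (2S,3R)-epoxy alcohol and so both side-chain stereocentres.

Step 13
Reactants: 21 [(2S,3R)-2,3-dimethyloxiran-2-yl]methanol
Product: 22 (2R,3R)-2,3-dimethyloxirane-2-carboxylic acid
Conditions: RuCl3 (2 mol %), NaIO4, CCl4/MeCN/H2O, 0 °C to rt
Reagents that add atoms: water, O
Why: RuO4 generated in the flask oxidises the primary alcohol through the aldehyde hydrate to the acid without opening the oxirane (the descriptor at C2 changes only through priorities).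

Step 14
Reactants: 23 benzaldehyde
Product: 24 benzoic acid
Conditions: KHSO5 (as 2KHSO5·KHSO4·K2SO4), DMF, rt
Reagents that add atoms: potassium peroxymonosulfate KHSO5, [K+].OOS(=O)(=O)[O-]
Why: peroxymonosulfate oxidation of the aldehyde gives the acid used for the C3 ester.

**Fragment union and endgame**

Step 15
Reactants: 9 (5S)-3-(bromomethyl)-5-[(1Z)-2-iodoprop-1-en-1-yl]furan-2(5H)-one; 18 (3E)-6-{[tert-butyl(dimethyl)silyl]oxy}-3-methylhex-3-enal
Product: 26 (4R,5S)-4-[(1S,3E)-6-{[tert-butyl(dimethyl)silyl]oxy}-1-hydroxy-3-methylhex-3-en-1-yl]-5-[(1Z)-2-iodoprop-1-en-1-yl]-3-methylideneoxolan-2-one, via allylzinc bromide 25 (not isolated)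
Conditions: Zn dust, THF/sat. aq. NH4Cl, 0 °C to rt
Reagents that add atoms: none
Why: in this Barbier allylation the allylzinc attacks the aldehyde through ring carbon C7 on the face anti to the C6 alkenyl group (trans lactone, exocyclic methylene restored), and the ring-locked allyl geometry in a chair transition state gives the anti adduct, the 8S carbinol, which is inverted in step 20; the alkenyl iodide is inert to zinc.

Step 16
Reactants: 26 (4R,5S)-4-[(1S,3E)-6-{[tert-butyl(dimethyl)silyl]oxy}-1-hydroxy-3-methylhex-3-en-1-yl]-5-[(1Z)-2-iodoprop-1-en-1-yl]-3-methylideneoxolan-2-one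
Product: 27 (4R,5S)-4-[(1S,3E)-1,6-dihydroxy-3-methylhex-3-en-1-yl]-5-[(1Z)-2-iodoprop-1-en-1-yl]-3-methylideneoxolan-2-one
Conditions: HF·pyridine, THF/pyridine, 0 °C
Reagents that add atoms: none
Why: fluoride-driven desilylation frees the primary C3 alcohol under conditions that leave the lactone and the alkenyl iodide alone.

Step 17
Reactants: 27 (4R,5S)-4-[(1S,3E)-1,6-dihydroxy-3-methylhex-3-en-1-yl]-5-[(1Z)-2-iodoprop-1-en-1-yl]-3-methylideneoxolan-2-one
Product: 28 (3E,6S)-6-hydroxy-6-[(2S,3R)-2-[(1Z)-2-iodoprop-1-en-1-yl]-4-methylidene-5-oxooxolan-3-yl]-4-methylhex-3-enal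
Conditions: TEMPO (10 mol %), PhI(OAc)2, CH2Cl2, rt; used crude
Reagents that add atoms: none
Why: the oxoammonium oxidation is selective for the primary alcohol over the hindered secondary C8 alcohol, so no protecting group is needed.

Step 18
Reactants: 28 (3E,6S)-6-hydroxy-6-[(2S,3R)-2-[(1Z)-2-iodoprop-1-en-1-yl]-4-methylidene-5-oxooxolan-3-yl]-4-methylhex-3-enal
Product: 29 (6R,7R,8S)-3,8-dihydroxygermacra-1(10)E,4Z,11(13)-trien-12,6-olide (mixture of C3 epimers)
Conditions: CrCl2 (8 equiv), NiCl2 (2 mol % of the chromium), degassed DMSO (5 mM), rt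
Reagents that add atoms: none
Why: in this Nozaki–Hiyama–Kishi macrocyclisation zerovalent nickel inserts into the C–I bond and hands the alkenyl group to chromium, and the alkenylchromium adds to the aldehyde with retention of the Z geometry; the free C8 hydroxyl is tolerated and the C3 mixture is levelled in step 19.

Step 19
Reactants: 29 (6R,7R,8S)-3,8-dihydroxygermacra-1(10)E,4Z,11(13)-trien-12,6-olide
Product: 30 (6R,7R,8S)-8-hydroxy-3-oxogermacra-1(10)E,4Z,11(13)-trien-12,6-olide
Conditions: activated MnO2 (excess), CH2Cl2, rt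
Reagents that add atoms: none
Why: MnO2 oxidises only the allylic C3 alcohol (both epimers) and leaves the non-allylic C8 alcohol.

Step 20
Reactants: 30 (6R,7R,8S)-8-hydroxy-3-oxogermacra-1(10)E,4Z,11(13)-trien-12,6-olide; 22 (2R,3R)-2,3-dimethyloxirane-2-carboxylic acid
Product: 31 (6R,7R,8R)-8-[(2R,3R)-2,3-dimethyloxirane-2-carbonyloxy]-3-oxogermacra-1(10)E,4Z,11(13)-trien-12,6-olide
Conditions: PPh3, DIAD (betaine preformed), toluene, 0 °C to rt
Reagents that add atoms: none
Why: Mitsunobu esterification displaces the activated C8 oxygen by the carboxylate in an SN2 step, which inverts C8 from S to R and installs the side chain in one operation.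

Step 21
Reactants: 31 (6R,7R,8R)-8-[(2R,3R)-2,3-dimethyloxirane-2-carbonyloxy]-3-oxogermacra-1(10)E,4Z,11(13)-trien-12,6-olide
Product: 32 (3S,6R,7R,8R)-8-[(2R,3R)-2,3-dimethyloxirane-2-carbonyloxy]-3-hydroxygermacra-1(10)E,4Z,11(13)-trien-12,6-olide
Conditions: (R)-2-methyl-CBS-oxazaborolidine (0.5 equiv), catecholborane, toluene, −78 °C; MeOH, pH 7 buffer
Reagents that add atoms: none
Why: Corey–Bakshi–Shibata reduction with the R catalyst, the α-methyl alkenyl group acting as the large and C2H2 as the small substituent, delivers hydride to give the 3S allylic alcohol; the lactone, the esters and the alkenes are not touched at −78 °C.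

Step 22
Reactants: 32 (3S,6R,7R,8R)-8-[(2R,3R)-2,3-dimethyloxirane-2-carbonyloxy]-3-hydroxygermacra-1(10)E,4Z,11(13)-trien-12,6-olide; 24 benzoic acid
Product: 33 (3S,6R,7R,8R)-3-benzoyloxy-8-[(2R,3R)-2,3-dimethyloxirane-2-carbonyloxy]germacra-1(10)E,4Z,11(13)-trien-12,6-olide
Conditions: DCC, DMAP (cat.), CH2Cl2, 0 °C to rt
Reagents that add atoms: none
Why: Steglich esterification acylates the only free hydroxyl with retention at C3.

Step 23
Reactants: 33 (3S,6R,7R,8R)-3-benzoyloxy-8-[(2R,3R)-2,3-dimethyloxirane-2-carbonyloxy]germacra-1(10)E,4Z,11(13)-trien-12,6-olide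
Product: 34 (1R,3S,6R,7R,8R,10R)-3-benzoyloxy-1,10-epoxy-8-[(2R,3R)-2,3-dimethyloxirane-2-carbonyloxy]germacra-4Z,11(13)-dien-12,6-olide (target)
Conditions: dimethyldioxirane (1.1 equiv, acetone solution), CH2Cl2, −20 °C
Reagents that add atoms: dimethyldioxirane, CC1(C)OO1
Why: the neutral electrophilic epoxidation takes only the isolated trisubstituted C1=C10 alkene (C4=C5 is deactivated by two allylic acyloxy groups, C11=C13 is electron-poor), and attack on the exposed outer face of the E alkene gives the trans (1R,10R) oxirane found in natural heliangolide epoxides.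

**Compound list**

1 | acrolein (prop-2-enal) | C=CC=O | starting material
2 | prop-1-yn-1-ylmagnesium bromide | CC#C[Mg]Br | starting material
3 | rac-hex-1-en-4-yn-3-ol | C=CC(O)C#CC | intermediate
4 | cyclic sodium alkenylalanate (sodium 5-ethenyl-2,2-bis(2-methoxyethoxy)-3-methyl-2,5-dihydro-1,2-oxaluminol-2-uide) | [Na+].C=CC1C=C(C)[Al-](OCCOC)(OCCOC)O1 | intermediate
5 | rac-(4Z)-5-iodohexa-1,4-dien-3-ol | C=CC(O)/C=C(/C)I | intermediate
6 | (3S,4Z)-5-iodohexa-1,4-dien-3-ol | C=C[C@H](O)/C=C(/C)I | intermediate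
7 | 2-(bromomethyl)prop-2-enoic acid | C=C(CBr)C(=O)O | starting material
8 | (3S,4Z)-5-iodohexa-1,4-dien-3-yl 2-(bromomethyl)prop-2-enoate | C=C[C@H](OC(=O)C(=C)CBr)/C=C(/C)I | intermediate
9 | (5S)-3-(bromomethyl)-5-[(1Z)-2-iodoprop-1-en-1-yl]furan-2(5H)-one | BrCC1=C[C@@H](/C=C(/C)I)OC1=O | intermediate
10 | but-3-yn-1-ol | C#CCCO | starting material
11 | 1-[(but-3-yn-1-yloxy)methyl]-4-methoxybenzene | C#CCCOCc1ccc(OC)cc1 | intermediate
12 | oxirane | C1CO1 | starting material
13 | [(1E)-4-[(4-methoxybenzyl)oxy]-2-methylbut-1-en-1-yl]dimethylalane | C[Al](C)/C=C(\C)CCOCc1ccc(OC)cc1 | intermediate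
14 | lithium butyl[(1E)-4-[(4-methoxybenzyl)oxy]-2-methylbut-1-en-1-yl]dimethylaluminate | [Li+].CCCC[Al-](C)(C)/C=C(\C)CCOCc1ccc(OC)cc1 | intermediate
15 | (3E)-6-[(4-methoxybenzyl)oxy]-4-methylhex-3-en-1-ol | OCC/C=C(\C)CCOCc1ccc(OC)cc1 | intermediate
16 | tert-butyl{[(3E)-6-[(4-methoxybenzyl)oxy]-4-methylhex-3-en-1-yl]oxy}dimethylsilane | CC(C)(C)[Si](C)(C)OCC/C=C(\C)CCOCc1ccc(OC)cc1 | intermediate
17 | (3E)-6-{[tert-butyl(dimethyl)silyl]oxy}-3-methylhex-3-en-1-ol | CC(C)(C)[Si](C)(C)OCC/C=C(\C)CCO | intermediate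
18 | (3E)-6-{[tert-butyl(dimethyl)silyl]oxy}-3-methylhex-3-enal | CC(C)(C)[Si](C)(C)OCC/C=C(\C)CC=O | intermediate
19 | methyl (2Z)-2-methylbut-2-enoate | C/C=C(/C)C(=O)OC | starting material
20 | (2Z)-2-methylbut-2-en-1-ol | C/C=C(/C)CO | intermediate
21 | [(2S,3R)-2,3-dimethyloxiran-2-yl]methanol | OC[C@]1(C)O[C@@H]1C | intermediate
22 | (2R,3R)-2,3-dimethyloxirane-2-carboxylic acid | OC(=O)[C@]1(C)O[C@@H]1C | intermediate
23 | benzaldehyde | O=Cc1ccccc1 | starting material
24 | benzoic acid | OC(=O)c1ccccc1 | intermediate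
25 | allylzinc bromide of 9 (bromo{[(5S)-5-[(1Z)-2-iodoprop-1-en-1-yl]-2-oxo-2,5-dihydrofuran-3-yl]methyl}zinc) | Br[Zn]CC1=C[C@@H](/C=C(/C)I)OC1=O | intermediate
26 | (4R,5S)-4-[(1S,3E)-6-{[tert-butyl(dimethyl)silyl]oxy}-1-hydroxy-3-methylhex-3-en-1-yl]-5-[(1Z)-2-iodoprop-1-en-1-yl]-3-methylideneoxolan-2-one | C=C1C(=O)O[C@H](/C=C(/C)I)[C@H]1[C@@H](O)C/C(C)=C/CCO[Si](C)(C)C(C)(C)C | intermediate
27 | (4R,5S)-4-[(1S,3E)-1,6-dihydroxy-3-methylhex-3-en-1-yl]-5-[(1Z)-2-iodoprop-1-en-1-yl]-3-methylideneoxolan-2-one | C=C1C(=O)O[C@H](/C=C(/C)I)[C@H]1[C@@H](O)C/C(C)=C/CCO | intermediate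
28 | (3E,6S)-6-hydroxy-6-[(2S,3R)-2-[(1Z)-2-iodoprop-1-en-1-yl]-4-methylidene-5-oxooxolan-3-yl]-4-methylhex-3-enal | C=C1C(=O)O[C@H](/C=C(/C)I)[C@H]1[C@@H](O)C/C(C)=C/CC=O | intermediate
29 | (6R,7R,8S)-3,8-dihydroxygermacra-1(10)E,4Z,11(13)-trien-12,6-olide, C3 epimers | C=C1C(=O)O[C@@H]2/C=C(/C)C(O)C/C=C(\C)C[C@H](O)[C@@H]12 | intermediate
30 | (6R,7R,8S)-8-hydroxy-3-oxogermacra-1(10)E,4Z,11(13)-trien-12,6-olide | C=C1C(=O)O[C@@H]2/C=C(/C)C(=O)C/C=C(\C)C[C@H](O)[C@@H]12 | intermediate
31 | (6R,7R,8R)-8-[(2R,3R)-2,3-dimethyloxirane-2-carbonyloxy]-3-oxogermacra-1(10)E,4Z,11(13)-trien-12,6-olide | C=C1C(=O)O[C@@H]2/C=C(/C)C(=O)C/C=C(\C)C[C@@H](OC(=O)[C@]3(C)O[C@@H]3C)[C@@H]12 | intermediate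
32 | (3S,6R,7R,8R)-8-[(2R,3R)-2,3-dimethyloxirane-2-carbonyloxy]-3-hydroxygermacra-1(10)E,4Z,11(13)-trien-12,6-olide | C=C1C(=O)O[C@@H]2/C=C(/C)[C@@H](O)C/C=C(\C)C[C@@H](OC(=O)[C@]3(C)O[C@@H]3C)[C@@H]12 | intermediate
33 | (3S,6R,7R,8R)-3-benzoyloxy-8-[(2R,3R)-2,3-dimethyloxirane-2-carbonyloxy]germacra-1(10)E,4Z,11(13)-trien-12,6-olide | C=C1C(=O)O[C@@H]2/C=C(/C)[C@@H](OC(=O)c3ccccc3)C/C=C(\C)C[C@@H](OC(=O)[C@]3(C)O[C@@H]3C)[C@@H]12 | intermediate
34 | (1R,3S,6R,7R,8R,10R)-3-benzoyloxy-1,10-epoxy-8-[(2R,3R)-2,3-dimethyloxirane-2-carbonyloxy]germacra-4Z,11(13)-dien-12,6-olide | C=C1C(=O)O[C@@H]2/C=C(/C)[C@@H](OC(=O)c3ccccc3)C[C@H]3O[C@]3(C)C[C@@H](OC(=O)[C@]3(C)O[C@@H]3C)[C@@H]12 | target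

**Totals**

Total step count: 23.
Longest linear sequence: 14 steps (steps 1–5, then 15–23; the branch 6–10, then 15–23, is equally long).

**Three steps most likely to fail**

1. Step 18 (closure of the strained ten-membered ring, with oligomerisation as the competing path). The fallback sets out from 9 and 15 and comes back at 29. The order of the two carbon–carbon bond formations is exchanged so that the ring is closed by allylation at C7–C8 instead of alkenylation at C3–C4. Bromide 9 is converted with KOAc in DMF into allylic acetate F1, which does not react with divalent chromium. Alcohol 15 is oxidised with Dess–Martin periodinane to aldehyde F2. Intermolecular CrCl2/NiCl2 coupling of the two gives allylic alcohol F3 (C3 epimers, levelled in step 19). DDQ removes the benzyl ether to give diol F4, and TEMPO/PhI(OAc)2 oxidises its primary alcohol to hydroxy aldehyde F5. Pd(PPh3)4 with InI then turns the allylic acetate into an allylindium species that closes the ring by intramolecular allylation of the C8 aldehyde anti to the C6 substituent, giving diol 29.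

2. Step 20 (Mitsunobu inversion of a hindered secondary alcohol next to the lactone ring, with elimination towards C7 or C9 as the competing path). The fallback sets out from 30 and comes back at 31. The alcohol is converted with ClCH2SO2Cl and pyridine into chloromethanesulfonate F6. The sulfonate is then displaced with inversion by the caesium salt of acid 22 (Cs2CO3, 18-crown-6, toluene). This is an alkylation of the carboxylate by a small, very reactive leaving group instead of a redox condensation.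

3. Step 23 (the face of the C1=C10 alkene taken by the oxidant rests on the ring conformation alone). The fallback sets out from 33 and comes back at 34, and is used if the dioxirane attacks the wrong face. NBS in aqueous acetone forms the bromonium ion on that same exposed face, and water opens it at C10 from the other side, giving bromohydrin F7. Ag2O in CH2Cl2 then closes the oxirane by backside displacement of bromide by the C10 oxygen, which places the oxirane oxygen on the face opposite to the one the electrophile took.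

**Further compounds**

F1 | step 18 | [(5S)-5-[(1Z)-2-iodoprop-1-en-1-yl]-2-oxo-2,5-dihydrofuran-3-yl]methyl acetate | CC(=O)OCC1=C[C@@H](/C=C(/C)I)OC1=O
F2 | step 18 | (3E)-6-[(4-methoxybenzyl)oxy]-4-methylhex-3-enal | O=CC/C=C(\C)CCOCc1ccc(OC)cc1
F3 | step 18 | {5-[(1Z,5E)-3-hydroxy-8-[(4-methoxybenzyl)oxy]-2,6-dimethylocta-1,5-dien-1-yl]-2-oxo-2,5-dihydrofuran-3-yl}methyl acetate (ring carbon as in 9; carbinol epimers) | CC(=O)OCC1=C[C@@H](/C=C(/C)C(O)C/C=C(\C)CCOCc2ccc(OC)cc2)OC1=O
F4 | step 18 | {5-[(1Z,5E)-3,8-dihydroxy-2,6-dimethylocta-1,5-dien-1-yl]-2-oxo-2,5-dihydrofuran-3-yl}methyl acetate (ring carbon as in 9; carbinol epimers) | CC(=O)OCC1=C[C@@H](/C=C(/C)C(O)C/C=C(\C)CCO)OC1=O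
F5 | step 18 | {5-[(1Z,5E)-3-hydroxy-2,6-dimethyl-8-oxoocta-1,5-dien-1-yl]-2-oxo-2,5-dihydrofuran-3-yl}methyl acetate (ring carbon as in 9; carbinol epimers) | CC(=O)OCC1=C[C@@H](/C=C(/C)C(O)C/C=C(\C)CC=O)OC1=O
F6 | step 20 | (6R,7S,8S)-8-[(chloromethanesulfonyl)oxy]-3-oxogermacra-1(10)E,4Z,11(13)-trien-12,6-olide | C=C1C(=O)O[C@@H]2/C=C(/C)C(=O)C/C=C(\C)C[C@H](OS(=O)(=O)CCl)[C@@H]12
F7 | step 23 | (1S,3S,6R,7R,8R,10R)-3-benzoyloxy-1-bromo-8-[(2R,3R)-2,3-dimethyloxirane-2-carbonyloxy]-10-hydroxygermacra-4Z,11(13)-dien-12,6-olide | C=C1C(=O)O[C@@H]2/C=C(/C)[C@@H](OC(=O)c3ccccc3)C[C@H](Br)[C@](C)(O)C[C@@H](OC(=O)[C@]3(C)O[C@@H]3C)[C@@H]12
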